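**Strategy.** Ring B (C5–C6–C7–C8–C9–C10) is grown from the cyclopentanone of a trans-hydrindane made from the (S)-hydrindenedione 1, whose one bought stereocentre (C10) relays C5, C6 and C3 by substrate control. The key step is a Lewis-acid-catalysed diazoethane homologation of the 6β-acetoxy-3β-silyloxy hydrindan-9-one 10. Because the C9 carbonyl lies between quaternary C10 and the C7 methylene, only the C7–C9 bond should migrate: the five-membered ring becomes six-membered and the inserted carbon arrives as C8 with its methyl. The C9 ketone then carries the 9α-hydroxy side chain through methylenation, α-face epoxidation, ylide homologation to a vinyl carbinol and B-alkyl Suzuki coupling with a bromobutenolide.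

Key step: step 9

Remark: the target is read as 6β-acetoxy-3β,9α-dihydroxy-8α-methyl(8βH)-labd-13-en-16,15-olide of the normal (5α-H, 10β-methyl) series.
Remark: labdane numbering is used for every intermediate; in the hydrindanes C8 is absent and C7 is bonded to C9.
Assumption: 1 and 3-bromofuran-2(5H)-one 16 are taken as commercial; diazoethane is prepared separately as an ethereal solution from commercial N-ethyl-N-nitrosourea and KOH.

Step 1
Reactants: 1 (7aS)-7a-methyl-2,3,7,7a-tetrahydro-1H-indene-1,5(6H)-dione, the (S)-Hajos–Parrish ketone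
Product: 2 C9 ethylene ketal of 1
Conditions: 2-ethyl-2-methyl-1,3-dioxolane (reagent and solvent), ethylene glycol (cat.), p-TsOH·H2O (cat.), rt
Reagents that add atoms: 2-ethyl-2-methyl-1,3-dioxolane, CCC1(C)OCCO1
Why: Acid-catalysed transketalisation should take the saturated cyclopentanone carbonyl (C9) and leave the less electrophilic conjugated C3 carbonyl; no stereocentre is formed.

Step 2
Reactants: 2 C9 ethylene ketal of 1
Product: 3 4,4-dimethyl-Δ5(6)-3-ketone 9-ketal
Conditions: t-BuOK, MeI, t-BuOH/THF, 0 °C → rt
Reagents that add atoms: iodomethane, CI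
Why: Deconjugative α,α-dimethylation of an enone: the extended potassium dienolate is methylated twice at C4, which should leave the double bond at C5=C6 in the five-membered ring while the ketal shields C9.

Step 3
Reactants: 3 4,4-dimethyl-Δ5(6)-3-ketone 9-ketal
Product: 5 3β,6α-dihydroxy-5α-H 9-ketal, via bis-boryl adduct 4 (not isolated)
Conditions: BH3·THF, THF, 0 °C → rt; then aq. NaOH, H2O2, 0 °C → rt
Reagents that add atoms: hydrogen peroxide, OO
Why: Hydroboration–oxidation: borane should add syn to the α-face of C5=C6 (anti to the C10 methyl) with boron on C6, which sets 5α-H (trans ring fusion) and 6α-OH, and it also reduces the C3 ketone, whose epimers converge in step 4.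

Step 4
Reactants: 5 3β,6α-dihydroxy-5α-H 9-ketal
Product: 6 3,6-dioxo-5α-H 9-ketal
Conditions: Dess–Martin periodinane, pyridine, CH2Cl2, 0 °C → rt
Reagents that add atoms: none
Why: Dess–Martin oxidation should convert both secondary alcohols into ketones under buffered, non-enolising conditions, so the C5 stereocentre next to the new C6 ketone is kept.

Step 5
Reactants: 6 3,6-dioxo-5α-H 9-ketal
Product: 7 3β,6β-dihydroxy 9-ketal
Conditions: NaBH4, MeOH/THF, −20 → 0 °C
Reagents that add atoms: none
Why: Substrate-controlled borohydride reduction: axial (α-face) attack at C3 should give the equatorial 3β-alcohol, and α-face attack at the C6 cyclopentanone, whose β-face is screened by the C10 and 4β methyl groups, should give the 6β-alcohol.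

Step 6
Reactants: 7 3β,6β-dihydroxy 9-ketal
Product: 8 3β-TBS ether 6β-alcohol 9-ketal
Conditions: TBSCl, imidazole, DMF, rt
Reagents that add atoms: tert-butyldimethylsilyl chloride, CC(C)(C)[Si](C)(C)Cl
Why: Sterically controlled silylation should take the equatorial 3β-OH and leave the 6β-OH, which is flanked by the syn C10 and 4β methyl groups.

Step 7
Reactants: 8 3β-TBS ether 6β-alcohol 9-ketal
Product: 9 6β-acetate 3β-TBS ether 9-ketal
Conditions: Ac2O, DMAP (cat.), pyridine, 50 °C
Reagents that add atoms: acetic anhydride, CC(=O)OC(C)=O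
Why: DMAP-catalysed acyl transfer should acetylate the hindered 6β-OH while C9 is still a ketal, so no β-acyloxy ketone is exposed to base.

Step 8
Reactants: 9 6β-acetate 3β-TBS ether 9-ketal
Product: 10 6β-acetoxy-3β-TBSO-4,4,10-trimethyl-trans-hydrindan-9-one
Conditions: PPTS (cat.), acetone/H2O, 40 °C
Reagents that add atoms: water, O
Why: Mild acid hydrolysis of the dioxolane should free the C9 ketone without cleaving the hindered secondary silyl ether, and the absence of base avoids E1cB loss of the β-acetoxy group.

Step 9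
Reactants: 10 6β-acetoxy-3β-TBSO-4,4,10-trimethyl-trans-hydrindan-9-one
Product: 12 6β-acetoxy-3β-TBSO-8α-methyl-trans-decal-9-one, via 8β-methyl epimer 11 (not isolated)
Conditions: CH3CHN2 (Et2O solution), Sc(OTf)3 (10 mol%), CH2Cl2, −78 °C; then DBU (cat.), toluene, 60 °C
Reagents that add atoms: diazoethane, CC=[N+]=[N-]
Why: Lewis-acid-catalysed diazoalkane–ketone homologation (a Tiffeneau–Demjanov-type 1,2-shift): diazoethane adds to the Sc(III)-activated C9 carbonyl, and in the β-oxido diazonium species the C7–C9 bond migrates to the former diazo carbon with loss of N2. The closest known reaction type is the D-homoannulation of 17-oxo steroids with diazoalkanes, in which the methylene and not the quaternary α-carbon migrates. No ring is closed: the five-membered ring C5–C6–C7–C9–C10 is enlarged to six-membered ring B by insertion of the new C8 between C7 and C9. The new stereocentre C8 is α to the ketone and is set by thermodynamic control in the DBU stage, where the methyl should take the equatorial α position because the 8β-epimer 11 suffers a 1,3-diaxial clash with the C10 methyl. The step needs migration of C7 in preference to C10 and a single homologation; the first is secured by the neopentyl, quaternary nature of C10 and the second by the much greater hindrance of the product ketone, flanked by C10 and C8.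

Step 10
Reactants: 12 6β-acetoxy-3β-TBSO-8α-methyl-trans-decal-9-one
Product: 13 9(11)-exomethylene compound
Conditions: Zn, CH2Br2, TiCl4 (pre-formed reagent in THF), CH2Cl2, 0 °C → rt
Reagents that add atoms: dibromomethane, BrCBr
Why: Takai–Lombardo methylenation: the non-basic gem-dimetallic reagent should methylenate the hindered, enolisable C9 ketone without epimerising C8 and without touching the acetate.

Step 11
Reactants: 13 9(11)-exomethylene compound
Product: 14 9α,11-epoxide
Conditions: mCPBA, CH2Cl2, 0 °C
Reagents that add atoms: 3-chloroperoxybenzoic acid, OOC(=O)c1cccc(Cl)c1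
Why: Prilezhaev epoxidation: the peracid should approach the exocyclic alkene from the α-face, because the β-face at C9 is blocked by the axial C10 methyl, which sets C9 with oxygen α and C11 β.

Step 12
Reactants: 14 9α,11-epoxide
Product: 15 9α-hydroxy-9β-vinyl compound (C11=C12)
Conditions: Me3S+ I−, n-BuLi, THF, −10 °C → rt
Reagents that add atoms: trimethylsulfonium iodide (as its ylide), C[S+](C)C.[I-]
Why: Sulfonium-ylide homologation of an epoxide to the one-carbon-extended allylic alcohol: the ylide should open the oxirane at its CH2 terminus C11 and a second equivalent should trigger elimination of dimethyl sulfide to give C11=C12, the C9–O bond never being broken so that the 9α configuration is retained.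

Step 13
Reactants: 15 9α-hydroxy-9β-vinyl compound; 16 3-bromofuran-2(5H)-one
Product: 18 3-O-TBS ether of the target, via B-alkyl-9-BBN adduct 17 (not isolated)
Conditions: 9-BBN, THF, rt; then 16, Pd(dppf)Cl2 (cat.), Ph3As (cat.), Cs2CO3, DMF/H2O, rt
Reagents that add atoms: none
Why: Anti-Markovnikov hydroboration of the vinyl group followed by B-alkyl Suzuki–Miyaura coupling with the α-bromo butenolide should form the C12–C13 bond and deliver the α-substituted butenolide directly; no stereocentre is formed and the free tertiary alcohol is tolerated.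

Step 14
Reactants: 18 3-O-TBS ether of the target
Product: 19 6β-acetoxy-3β,9α-dihydroxy-8α-methyl(8βH)-labd-13-en-16,15-olide (target)
Conditions: HF·pyridine, pyridine/THF, 0 °C → rt
Reagents that add atoms: none
Why: Fluoride-mediated desilylation under buffered acidic conditions should free the 3β-OH while the hindered acetate, the tertiary alcohol and the butenolide stay intact.

**Compound list**

1 | (7aS)-7a-methyl-2,3,7,7a-tetrahydro-1H-indene-1,5(6H)-dione, (S)-Hajos–Parrish ketone (C10 quaternary, C9 cyclopentanone C=O, C3 enone C=O) | C[C@]12CCC(=O)C=C1CCC2=O | starting material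
2 | C9 ethylene ketal (1,3-dioxolane) of 1 | C[C@]12CCC(=O)C=C1CCC23OCCO3 | intermediate
3 | 4,4-dimethyl-Δ5(6)-3-ketone 9-ketal (alkene in the five-membered ring) | C[C@]12CCC(=O)C(C)(C)C1=CCC23OCCO3 | intermediate
4 | bis-boryl adduct: 6α-BH2, 3β-O-BH2, 5α-H, 9-ketal (idealised, not isolated) | B[C@H]1CC2(OCCO2)[C@@]2(C)CC[C@H](OB)C(C)(C)[C@H]12 | intermediate
5 | 3β,6α-dihydroxy-4,4,10-trimethyl-5α-hydrindane 9-ketal (trans-fused) | O[C@H]1CC2(OCCO2)[C@@]2(C)CC[C@H](O)C(C)(C)[C@H]12 | intermediate
6 | 3,6-dioxo-4,4,10-trimethyl-5α-hydrindane 9-ketal | O=C1CC2(OCCO2)[C@@]2(C)CCC(=O)C(C)(C)[C@H]12 | intermediate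
7 | 3β,6β-dihydroxy-4,4,10-trimethyl-5α-hydrindane 9-ketal | O[C@@H]1CC2(OCCO2)[C@@]2(C)CC[C@H](O)C(C)(C)[C@H]12 | intermediate
8 | 3β-(tert-butyldimethylsilyloxy)-6β-hydroxy 9-ketal | O[C@@H]1CC2(OCCO2)[C@@]2(C)CC[C@H](O[Si](C)(C)C(C)(C)C)C(C)(C)[C@H]12 | intermediate
9 | 6β-acetoxy-3β-(tert-butyldimethylsilyloxy) 9-ketal | CC(=O)O[C@@H]1CC2(OCCO2)[C@@]2(C)CC[C@H](O[Si](C)(C)C(C)(C)C)C(C)(C)[C@H]12 | intermediate
10 | 6β-acetoxy-3β-TBSO-4,4,10-trimethyl-trans-hydrindan-9-one | CC(=O)O[C@@H]1CC(=O)[C@@]2(C)CC[C@H](O[Si](C)(C)C(C)(C)C)C(C)(C)[C@H]12 | intermediate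
11 | 8β-methyl epimer of 12 (not isolated) | CC(=O)O[C@@H]1C[C@H](C)C(=O)[C@@]2(C)CC[C@H](O[Si](C)(C)C(C)(C)C)C(C)(C)[C@H]12 | intermediate
12 | 6β-acetoxy-3β-TBSO-4,4,8α,10β-tetramethyl-trans-decal-9-one (8β-H, 5α-H) | CC(=O)O[C@@H]1C[C@@H](C)C(=O)[C@@]2(C)CC[C@H](O[Si](C)(C)C(C)(C)C)C(C)(C)[C@H]12 | intermediate
13 | 9(11)-exomethylene analogue of 12 (C9=C11H2) | CC(=O)O[C@@H]1C[C@@H](C)C(=C)[C@@]2(C)CC[C@H](O[Si](C)(C)C(C)(C)C)C(C)(C)[C@H]12 | intermediate
14 | 9α,11-epoxide (spiro-oxirane, O α, CH2 β) | CC(=O)O[C@@H]1C[C@@H](C)[C@]3(CO3)[C@@]2(C)CC[C@H](O[Si](C)(C)C(C)(C)C)C(C)(C)[C@H]12 | intermediate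
15 | 6β-acetoxy-3β-TBSO-9α-hydroxy-9β-vinyl decalin (13,14,15,16-tetranorlabd-11-en-9α-ol) | CC(=O)O[C@@H]1C[C@@H](C)[C@](O)(C=C)[C@@]2(C)CC[C@H](O[Si](C)(C)C(C)(C)C)C(C)(C)[C@H]12 | intermediate
16 | 3-bromofuran-2(5H)-one | O=C1OCC=C1Br | starting material
17 | B-alkyl-9-BBN adduct of 15 (boron on C12, not isolated) | CC(=O)O[C@@H]1C[C@@H](C)[C@](O)(CCB3C4CCCC3CCC4)[C@@]2(C)CC[C@H](O[Si](C)(C)C(C)(C)C)C(C)(C)[C@H]12 | intermediate
18 | 3-O-TBS ether of the target | CC(=O)O[C@@H]1C[C@@H](C)[C@](O)(CCC3=CCOC3=O)[C@@]2(C)CC[C@H](O[Si](C)(C)C(C)(C)C)C(C)(C)[C@H]12 | intermediate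
19 | 6β-acetoxy-3β,9α-dihydroxy-8α-methyl(8βH)-labd-13-en-16,15-olide (CNP0513254.1) | CC(=O)O[C@@H]1C[C@@H](C)[C@](O)(CCC2=CCOC2=O)[C@@]2(C)CC[C@H](O)C(C)(C)[C@H]12 | target

**Step count.** Total: 14 steps. Longest linear sequence: 14 steps (1 → 19).

**Steps most likely to fail**

Step 9 (key step). The risk is a competing shift of the quaternary C10, spiro-oxirane formation from the diazoalkane adduct, or loss of the β-acetoxy group from 10 before the shift takes place. The fallback sets out from 10 and returns at 12. Homologation with an acceptor diazo compound, allyl diazoacetate with BF3·OEt2 at −78 °C, should insert cleanly on the methylene side and give the allyl β-keto ester F1. C-Methylation of its enolate (K2CO3, MeI, acetone) from the α-face should give the quaternary keto ester F2. Palladium-catalysed deallylation–decarboxylation (Pd(PPh3)4, HCO2H, Et3N, THF), followed by the same DBU equilibration, should then deliver 12. The C8 methyl then comes from an enolate alkylation and not from the diazo carbon.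

Step 12. The risk is a slow SN2 opening at the neopentyl-type C11 of the hindered spiro-epoxide, together with acyl transfer from the 6β-acetate to the ylide. The fallback sets out from 13 and returns at 15, and avoids any substitution at C11. Dihydroxylation of 13 (OsO4 cat., NMO, acetone/H2O) from the α-face should give the 9α,11-diol F3. Parikh–Doering oxidation of the primary alcohol (SO3·pyridine, DMSO, Et3N) should give the 9α-hydroxy aldehyde F4. Wittig methylenation (Ph3P=CH2, THF, −78 → 0 °C) should then give 15.

Step 13. The risk is decomposition of the base-sensitive bromobutenolide under the aqueous base, or slow transmetalation of the hindered γ-hydroxy alkylborane, so that protodeboronation wins. The fallback sets out from 15 (through borane 17) and returns at 18, with the butenolide carried in masked form. Borane 17 is coupled under the same palladium conditions with the more robust 3-bromo-2-(trimethylsilyl)furan F5 (from 3-bromofuran, LDA, TMSCl) to give the 2-silyl-3-alkylfuran F6. Peracid oxidation of the silylfuran (AcOOH, NaOAc, CH2Cl2) should place the carbonyl on the silylated carbon and give 18 with the required α-substituted butenolide regiochemistry.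

**Further compounds**

F1 | step 9 | allyl 6β-acetoxy-3β-TBSO-9-oxo-decalin-8-carboxylate (C8 epimerisable, unassigned) | CC(=O)O[C@@H]1CC(C(=O)OCC=C)C(=O)[C@@]2(C)CC[C@H](O[Si](C)(C)C(C)(C)C)C(C)(C)[C@H]12
F2 | step 9 | C8-methylated allyl β-keto ester (8α-methyl, 8β-CO2allyl; configuration lost on decarboxylation) | CC(=O)O[C@@H]1C[C@](C)(C(=O)OCC=C)C(=O)[C@@]2(C)CC[C@H](O[Si](C)(C)C(C)(C)C)C(C)(C)[C@H]12
F3 | step 12 | 9α,11-diol (6β-acetoxy-3β-TBSO-9α-hydroxy-9β-hydroxymethyl decalin) | CC(=O)O[C@@H]1C[C@@H](C)[C@](O)(CO)[C@@]2(C)CC[C@H](O[Si](C)(C)C(C)(C)C)C(C)(C)[C@H]12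
F4 | step 12 | 9α-hydroxy-9β-carbaldehyde (C11 aldehyde) | CC(=O)O[C@@H]1C[C@@H](C)[C@](O)(C=O)[C@@]2(C)CC[C@H](O[Si](C)(C)C(C)(C)C)C(C)(C)[C@H]12
F5 | step 13 | 3-bromo-2-(trimethylsilyl)furan | C[Si](C)(C)c1occc1Br
F6 | step 13 | 2-trimethylsilyl-3-alkylfuran coupling product (furan C3 bonded to C12) | CC(=O)O[C@@H]1C[C@@H](C)[C@](O)(CCc3ccoc3[Si](C)(C)C)[C@@]2(C)CC[C@H](O[Si](C)(C)C(C)(C)C)C(C)(C)[C@H]12
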